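**Numbering used below:** germacrane numbering. C1 is the ketal carbon (OMe) and C4 the quaternary C(Me)–O carbon. C5=C6 is the exocyclic alkene and C7 the butenolide β-carbon. C8 carries the tigloyl ester and C10 the methyl group. C11–C13 are the lactone α-carbon, lactone C=O and CH2OAc.

**Assumptions (one line each):**
- The target SMILES is taken literally: tigloyl (E) ester, ring-cis C5=C6 (E by CIP).
- The enantiomer of pinene and the sense of the NHK ligand are chosen to give 10R and 8S. They are not verified here.

## Retrosynthesis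

1. Vernolide-B ⇐ the C8/C13 diol, by late acetylation and tigloylation. The tiglate is kept off until the end so that no acyl transfer or acetate E1cB occurs in the base step.
2. The 9-membered oxa-bridge and the ring-cis (E-CIP) alkylidene butenolide are closed last by an intramolecular vinylogous aldol at C5–C6, then dehydration. This is done across a cis-2,5-THF methyl ketal (the ring-cis geometry is imposed by the ring).
3. The THF methyl ketal comes from the C1 ketone, the C4 tertiary OH and MeOH. C4 stereochemistry comes from (R)-linalool and C10 from Brown crotylation.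
4. C7–C8 is made by an NHK coupling of a C8 aldehyde with a 4-bromobutenolide. The bromobutenolide comes from (E)-2,3-dibromobutenediol by Pd-catalysed carbonylative lactonization.
5. Ring-forming order: butenolide (step 9), THF ketal (step 14), 9-membered oxonane (step 15).

## Steps

**Step 1**
Reactants: 1, (R)-linalool
Product: 2, (2R)-2-methylpentane-1,2,5-triol
Conditions: O3, CH2Cl2/MeOH, –78 °C; then NaBH4, –78 → 0 °C
Reagents that add atoms: ozone, [O-][O+]=O (its O atoms end up as the C1 and C5 hydroxyl oxygens). NaBH4 adds only H.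
Why: Ozonolysis cleaves both alkenes and reductive work-up gives the triol. The quaternary carbinol C4 is untouched, so its (R) configuration is retained. The vinyl carbon becomes C5 and the prenyl CH becomes C1.

**Step 2**
Reactants: 2
Product: 3, 3-[(4R)-2,2,4-trimethyl-1,3-dioxolan-4-yl]propan-1-ol
Conditions: 2,2-dimethoxypropane, CSA (cat.), CH2Cl2, rt
Reagents that add atoms: 2,2-dimethoxypropane, COC(C)(C)OC (supplies the isopropylidene)
Why: Acetonide formation is selective for the 1,2-diol (C4-OH/C5-OH), masking C5 as a latent aldehyde and leaving C1-OH free.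

**Step 3**
Reactants: 3
Product: 4, 3-[(4R)-2,2,4-trimethyl-1,3-dioxolan-4-yl]propanal
Conditions: DMP, NaHCO3, CH2Cl2, 0 °C → rt
Reagents that add atoms: none
Why: Dess–Martin oxidation of the primary alcohol. No stereocentre is affected.

**Step 4**
Reactants: 4
Product: 5, (3R,4S)-3-methyl-6-[(4R)-2,2,4-trimethyl-1,3-dioxolan-4-yl]hex-1-en-4-ol
Conditions: (E)-crotyl-B(Ipc)2 (from (E)-2-butene, n-BuLi/KOtBu, (+)-Ipc2BOMe, BF3·OEt2), THF, –78 °C; then NaOH, H2O2
Reagents that add atoms: (E)-crotyldiisopinocampheylborane, C/C=C/CB(C1CC2CC(C1C)C2(C)C)C1CC2CC(C1C)C2(C)C (supplies C8, C9, C10, C14)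
Why: Brown asymmetric crotylation goes through a chair transition state. The reagent sets the methyl-bearing carbon C10 as R, with anti OH/Me. The C1 carbinol centre is destroyed later. The remote C4 centre does not interfere.

**Step 5**
Reactants: 5
Product: 6, triethylsilyl ether of 5 (C1-OTES)
Conditions: TESCl, imidazole, DMF, 0 °C → rt
Reagents that add atoms: TESCl, CC[Si](Cl)(CC)CC
Why: Protecting C1-OH prevents lactol or lactone formation and over-oxidation in steps 6–7.

**Step 6**
Reactants: 6
Product: 7, (3R,4S)-3-methyl-4-(triethylsilyloxy)-6-[(4R)-2,2,4-trimethyl-1,3-dioxolan-4-yl]hexan-1-ol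
Conditions: 9-BBN, THF, 0 °C → rt; then NaBO3·4H2O (or H2O2/NaOH), THF/H2O
Reagents that add atoms: hydrogen peroxide/perborate, OO (its O becomes the C8-OH)
Why: Hydroboration–oxidation is anti-Markovnikov on the terminal C9=C8 alkene. It is the only alkene in the molecule, so chemoselectivity is not an issue. The stereocentres are untouched.

**Step 7**
Reactants: 7
Product: 8, (3R,4S)-3-methyl-4-(triethylsilyloxy)-6-[(4R)-2,2,4-trimethyl-1,3-dioxolan-4-yl]hexanal (the C8 aldehyde)
Conditions: DMP, NaHCO3, CH2Cl2, rt
Reagents that add atoms: none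
Why: Oxidation of the primary alcohol. C10 is β to the aldehyde and C1 is silylated, so there is no epimerisation pathway.

**Step 8**
Reactants: 9, (E)-2,3-dibromobut-2-ene-1,4-diol (commercial)
Product: 10, (E)-2,3-dibromo-4-(tert-butyldiphenylsilyloxy)but-2-en-1-ol
Conditions: TBDPSCl (0.9 equiv), imidazole, DMF, 0 °C → rt
Reagents that add atoms: TBDPSCl, CC(C)(C)[Si](Cl)(c1ccccc1)c1ccccc1
Why: Statistical mono-silylation of the symmetric diol. Recovered diol is recycled. The free CH2OH now determines which C–Br undergoes carbonylation.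

**Step 9**
Reactants: 10
Product: 11, 4-bromo-3-[(TBDPS-oxy)methyl]furan-2(5H)-one
Conditions: Pd(PPh3)4 (5 mol%), CO (1 atm), Et3N, MeCN, 60 °C
Reagents that add atoms: carbon monoxide, [C-]#[O+] (becomes C12)
Why: Pd-catalysed carbonylative lactonization (hydroxy-directed alkoxycarbonylation). In the E-diol the free CH2OH is cis to the bromide on the other carbon. Insertion at that C–Br and capture by the OH gives the butenolide with CH2OTBDPS on C11 and Br on C7. The protected arm cannot cyclise, so over-carbonylation to a bis-lactone is avoided.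

**Step 10**
Reactants: 8 and 11
Product: 12, 4-[(1S,3R,4S)-1-hydroxy-3-methyl-4-(TESO)-6-((4R)-2,2,4-trimethyl-1,3-dioxolan-4-yl)hexyl]-3-(TBDPSO-methyl)furan-2(5H)-one
Conditions: CrCl2 (cat.), chiral sulfonamide ligand L* (Kishi type, sense giving 8S), NiCl2 (cat.), Mn, TMSCl, MeCN/DMF, rt; then aqueous work-up
Reagents that add atoms: none (any TMS ether formed in situ is cleaved in work-up)
Why: Nozaki–Hiyama–Kishi coupling: the vinyl-Cr(III) species from the β-bromo-enoate adds chemoselectively to the aldehyde, and the lactone, silyl ethers and acetonide are inert. The chiral ligand (reagent control) sets C8 as S, because the remote C10 centre gives poor substrate control.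

**Step 11**
Reactants: 12
Product: 13, C8-TBS ether of 12
Conditions: TBSOTf, 2,6-lutidine, CH2Cl2, –78 °C
Reagents that add atoms: TBSOTf, CC(C)(C)[Si](C)(C)OS(=O)(=O)C(F)(F)F
Why: Protecting C8-OH stops DMP from oxidising it in step 13. It also avoids an O→C acyl transfer from a C8 tiglate onto the C6 dienolate in step 15. C8 configuration is retained.

**Step 12**
Reactants: 13
Product: 14, triol with C1-OH, C4-OH and C5-OH free (C8-OTBS and C13-OTBDPS retained)
Conditions: AcOH/THF/H2O (3:1:1), 40 °C
Reagents that add atoms: none (acetone and TES-OH/TES-OAc are lost)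
Why: Acid hydrolysis removes the secondary TES ether and the acetonide together. The hindered secondary TBS and primary TBDPS ethers survive.

**Step 13**
Reactants: 14
Product: 15, C1 ketone / C4-OH / C5 aldehyde
Conditions: DMP (2.5 equiv), NaHCO3, CH2Cl2, 0 °C
Reagents that add atoms: none
Why: DMP oxidises the secondary C1-OH and the primary C5-OH. The tertiary C4-OH is untouched, and C4 is quaternary so it cannot epimerise. Buffering at 0 °C limits epimerisation of C10, which is α to the new ketone, and limits lactol formation.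

**Step 14**
Reactants: 15
Product: 16, THF methyl ketal with C5 aldehyde (C1 = S, C4 = R)
Conditions: MeOH (10 equiv), HC(OMe)3, PPTS (cat.), CH2Cl2, rt; separate the C1 epimers and re-equilibrate the unwanted one with PPTS/MeOH
Reagents that add atoms: methanol, CO (supplies OMe); trimethyl orthoformate, COC(OC)OC (water scavenger)
Why: The γ-hydroxy ketone forms a hemiketal and then a methyl ketal under thermodynamic control. Only the C1 epimer cis to C4 (1S,4R) can bridge in step 15, and the epimers interconvert under acid. The hindered α-quaternary C5 aldehyde does not acetalise appreciably. After ketalisation C10 is configurationally locked.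

**Step 15**
Reactants: 16
Product: 17, C5-hydroxy/C6-H aldol macrocycle (C5/C6 stereocentres undefined, removed in step 16)
Conditions: KHMDS (1.1 equiv), THF, –78 °C, 2 mM, slow addition
Reagents that add atoms: none
Why: Intramolecular vinylogous aldol. The γ-dienolate of the butenolide (C6) adds to the non-enolisable C5 aldehyde. The cis-2,5-disubstituted THF pre-organises the two arms to close the 9-membered oxa-bridged ring. C5 and C6 are temporary centres and no other base-labile site is present.

**Step 16**
Reactants: 17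
Product: 18, macrocycle with TBS at C8 and TBDPS at C13 (the 5,6-alkylidene butenolide)
Conditions: MsCl, Et3N, CH2Cl2, 0 °C; then DBU, rt
Reagents that add atoms: none (the mesylate is lost)
Why: Mesylation followed by E1cB elimination (acidic C6-H). Ring size forces the ring-cis alkene, which is E by CIP as in the target.

**Step 17**
Reactants: 18
Product: 19, C8/C13 diol
Conditions: TBAF, AcOH (buffer), THF, 0 °C → rt
Reagents that add atoms: none
Why: Fluoride removes the TBS and TBDPS ethers. The ketal is base-stable, and AcOH buffering protects the enol lactone.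

**Step 18**
Reactants: 19
Product: 20, C13-acetate with free C8-OH
Conditions: Ac2O (1.1 equiv), pyridine, DMAP (cat.), CH2Cl2, –20 °C
Reagents that add atoms: acetic anhydride, CC(=O)OC(C)=O
Why: The primary allylic OH is acylated selectively over the hindered secondary C8-OH.

**Step 19**
Reactants: 20
Product: 21, Vernolide-B
Conditions: tigloyl chloride, Et3N, DMAP, CH2Cl2, 0 → rt
Reagents that add atoms: tigloyl chloride, C/C=C(\C)C(=O)Cl
Why: Acylation of the hindered C8-OH. The (E)-tiglate geometry comes from the reagent, C8 is unchanged, and the ketal and enol lactone survive.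

## Compound list

| No. | Name | SMILES | Role |
|---|---|---|---|
| 1 | (3R)-3,7-dimethylocta-1,6-dien-3-ol, (R)-linalool | C=C[C@](C)(O)CCC=C(C)C | starting material |
| 2 | (2R)-2-methylpentane-1,2,5-triol | OC[C@](C)(O)CCCO | intermediate |
| 3 | 3-[(4R)-2,2,4-trimethyl-1,3-dioxolan-4-yl]propan-1-ol | OCCC[C@]1(C)COC(C)(C)O1 | intermediate |
| 4 | 3-[(4R)-2,2,4-trimethyl-1,3-dioxolan-4-yl]propanal | O=CCC[C@]1(C)COC(C)(C)O1 | intermediate |
| 5 | (3R,4S)-3-methyl-6-[(4R)-trimethyldioxolanyl]hex-1-en-4-ol | C=C[C@@H](C)[C@@H](O)CC[C@]1(C)COC(C)(C)O1 | intermediate |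
| 6 | C1-TES ether of 5 | C=C[C@@H](C)[C@@H](O[Si](CC)(CC)CC)CC[C@]1(C)COC(C)(C)O1 | intermediate |
| 7 | (3R,4S)-3-methyl-4-(TESO)-6-[(4R)-trimethyldioxolanyl]hexan-1-ol | OCC[C@@H](C)[C@@H](O[Si](CC)(CC)CC)CC[C@]1(C)COC(C)(C)O1 | intermediate |
| 8 | (3R,4S)-3-methyl-4-(TESO)-6-[(4R)-trimethyldioxolanyl]hexanal | O=CC[C@@H](C)[C@@H](O[Si](CC)(CC)CC)CC[C@]1(C)COC(C)(C)O1 | intermediate |
| 9 | (E)-2,3-dibromobut-2-ene-1,4-diol | OC/C(Br)=C(Br)/CO | starting material |
| 10 | (E)-2,3-dibromo-4-(TBDPSO)but-2-en-1-ol | OC/C(Br)=C(Br)/CO[Si](c1ccccc1)(c1ccccc1)C(C)(C)C | intermediate |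
| 11 | 4-bromo-3-[(TBDPS-oxy)methyl]furan-2(5H)-one | O=C1OCC(Br)=C1CO[Si](c1ccccc1)(c1ccccc1)C(C)(C)C | intermediate |
| 12 | NHK adduct (8S) | O=C1OCC([C@@H](O)C[C@@H](C)[C@@H](O[Si](CC)(CC)CC)CC[C@]2(C)COC(C)(C)O2)=C1CO[Si](c1ccccc1)(c1ccccc1)C(C)(C)C | intermediate |
| 13 | C8-TBS ether of 12 | O=C1OCC([C@@H](O[Si](C)(C)C(C)(C)C)C[C@@H](C)[C@@H](O[Si](CC)(CC)CC)CC[C@]2(C)COC(C)(C)O2)=C1CO[Si](c1ccccc1)(c1ccccc1)C(C)(C)C | intermediate |
| 14 | triol (C1-OH, C4-OH, C5-OH free) | O=C1OCC([C@@H](O[Si](C)(C)C(C)(C)C)C[C@@H](C)[C@@H](O)CC[C@@](C)(O)CO)=C1CO[Si](c1ccccc1)(c1ccccc1)C(C)(C)C | intermediate |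
| 15 | C1 ketone / C4-OH / C5 aldehyde | O=C1OCC([C@@H](O[Si](C)(C)C(C)(C)C)C[C@@H](C)C(=O)CC[C@@](C)(O)C=O)=C1CO[Si](c1ccccc1)(c1ccccc1)C(C)(C)C | intermediate |
| 16 | THF methyl ketal aldehyde (1S,4R) | O=C1OCC([C@@H](O[Si](C)(C)C(C)(C)C)C[C@@H](C)[C@]2(OC)CC[C@](C)(C=O)O2)=C1CO[Si](c1ccccc1)(c1ccccc1)C(C)(C)C | intermediate |
| 17 | aldol macrocycle (C5-OH, C6-H) | CC(C)(C)[Si](C)(C)O[C@H]1C[C@@H](C)[C@]2(OC)CC[C@](C)(C(O)C3OC(=O)C(CO[Si](c4ccccc4)(c4ccccc4)C(C)(C)C)=C31)O2 | intermediate |
| 18 | alkylidene butenolide macrocycle, C8-OTBS, C13-OTBDPS | CC(C)(C)[Si](C)(C)O[C@H]1C[C@@H](C)[C@]2(OC)CC[C@](C)(/C=C3/OC(=O)C(CO[Si](c4ccccc4)(c4ccccc4)C(C)(C)C)=C31)O2 | intermediate |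
| 19 | C8/C13 diol | O[C@H]1C[C@@H](C)[C@]2(OC)CC[C@](C)(/C=C3/OC(=O)C(CO)=C31)O2 | intermediate |
| 20 | C13-acetate, C8-OH | O[C@H]1C[C@@H](C)[C@]2(OC)CC[C@](C)(/C=C3/OC(=O)C(COC(C)=O)=C31)O2 | intermediate |
| 21 | Vernolide-B | C/C=C(\C)C(=O)O[C@H]1C[C@@H](C)[C@]2(OC)CC[C@](C)(/C=C3/OC(=O)C(COC(C)=O)=C31)O2 | target |

**Total steps:** 19. **Longest linear sequence:** 17 (linalool → 8 in 7 steps, then steps 10–19).

## Three steps most likely to fail

1. **Step 15 (macro vinylogous aldol).** The 9-membered oxa-bridged closure may be slow, and dimerisation or α-attack may compete. Fallback (different reaction): convert 16 to the C6-diethylphosphonate butenolide (NBS, then P(OEt)3) and close C5=C6 by intramolecular Horner–Wadsworth–Emmons (LiCl/DBU, Masamune–Roush). This directly gives the ring-cis alkene.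
2. **Step 10 (NHK of the β-bromobutenolide and C8 stereocontrol).** The vinyl bromide may be reduced or unreactive, and the ligand may give poor 8S selectivity. Fallback (different bond-forming method): use the 4-iodobutenolide, do an iPrMgCl·LiCl I/Mg exchange at –78 °C and add it to aldehyde 8, then oxidise with DMP and reduce the enone with (R)-Me-CBS/BH3 to set 8S by catalyst control.
3. **Steps 13–14 (double DMP oxidation, C10 epimerisation, C1 epimer ratio).** Lactol/lactone formation, epimerisation at C10 or an unfavourable C1 ketal ratio could occur. Fallback (different masking of C5): start from linalool's own vinyl group (6,7-epoxidation then H5IO6 cleavage in place of steps 1–3). Carry the vinyl through, oxidise C1 to the ketone, form the methyl ketal, and only then unmask the C5 aldehyde by OsO4/NaIO4.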